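The readings are simulated with made-up constants, and the scatter is random.

In a one-step world Q + E gives Z and Z stays, so a run climbs and sits. Elm and birch don't sit: Z falls from 59.6% to 53.4% in elm and, further, from 65.3% to 41.2% in birch, the flask with more E.

| setting | elm | birch | west | north-west |
|---|---|---|---|---|
| Q | 0.40 M | 0.40 M | 0.40 M | 0.40 M |
| E | 0.68 M | 1.1 M | 0.480 M | 0.720 M |
| remark | run made earlier | run made earlier |  |  |
| time |  |  | 8.0 min | 8.0 min |

| run | time / min | Z / % |
|---|---|---|
| elm | 1.50 | 52.8 |
| elm | 3.00 | 59.6 |
| elm | 5.00 | 59.1 |
| elm | 6.00 | 57.1 |
| elm | 8.00 | 53.4 |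
| birch | 0.667 | 52.4 |
| birch | 1.33 | 63.8 |
| birch | 2.50 | 65.3 |
| birch | 4.00 | 58.2 |
| birch | 8.00 | 41.2 |

(each reading ± 0.5 percentage points)

- which of the two there is more of at the end, counted by the Q in each, west (J / Z)
- which of the two there is more of at the end, counted by the Q in each, north-west (J / Z)
- Z at the end, in percent of the Q charged, west
- Z at the end, in percent of the Q charged, north-west

I read this as E consuming Z, and I freeze the concentration [E] over the late stretch, which makes the loss pseudo-first-order with pace κ[E]. The late paces read 0.0338 /min in elm and 0.0864 /min in birch. I don't know [E] there, but both had the same Q charged, so I suppose they spent the same E. The difference of paces over the difference of charges then gives κ, the late loss constant of Z per molar of E: 0.125 /M/min. The objection is that Q still feeding Z would make both paces read low, and two runs for two unknowns offer no check. I accept both.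

North-west lies close to elm, so I shift elm's last reading. North-west's peak gains 0.54 percentage points on the line through the two peak readings, and its extra pace costs 1.3 points, which gives my estimate of 52.6%.

West lies far off. The line gives west a peak of 56.9%, which I place at 4.25 min by stretching elm's time with the charge ratio. Subtracting from west's charge the E I reckon spent in elm and birch, 0.410 M, leaves 0.0702 M. But west may spend less. Subtracting just the E held in that peak of Z leaves 0.252 M, which ignores the E lost with Z. I take the mean of the two as west's [E] and estimate 52.7%. On that estimate J can hold at most the remainder, 47.3%, so I expect Z to lead in west, and in north-west too.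

The forecast also says Z in both, but its numbers differ from mine: 50% for west and 54.5% for north-west, and of west it writes “decay nearly stops”.

West ends at 53.8% Z against 26.1% J, north-west at 53.0% Z against 18.5% J.

    Q + E → Z (k = 0.0307 /M/s)
    Q → X (k = 5.45 × 10⁻⁴ /s)
    2 Q → J (k = 0.0141 /M/s)
    Q + Z ⇌ L, settled at all times (K = 3.20 /M)
    E + Z → D (k = 0.00263 /M/s)
    2 Q → G (k = 2.87 × 10⁻⁶ /M/s)

In north-west, Z stands at 59.0% at 5.0 min with 49.6% of the E charge left, and 43.3% is left at 8.0 min. κ with the mean of those two amounts carries that 59.0% to 52.1%, against the 53.0% that stands. A neighbour like north-west but with 1.6 M of Q has 6.49% of its E left at 8.0 min, so κ[E] there comes to 0.00585 /min, and it holds 3.38% D.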